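**Retrosynthetic overview**

1. Feature: the C2 ketone and the C9 oxygen are 1,4-related across C1–C10 of ring A. That bond joins the α-carbon of the C2 carbonyl to the α-carbon of a C9 carbonyl, so no enolate/electrophile pairing makes it.
2. End game: target ⇐ C2-ketal bis-tiglate ⇐ 8α,9α-diol ⇐ isopropenyl-copper opening at C7 of a 7α,8α-epoxide ⇐ epoxidation directed by the 9α-alcohol ⇐ Δ7-en-9-one ⇐ cis-4,5-dimethyldecalin-2,9-dione.
3. Key: the dione ⇐ fluoride cleavage of the temporary C1–C9 bond of a siloxycyclopropyl ketone ⇐ rhodium carbenoid at C1 adding to the C9=C10 enol silane (forms C1–C10 and C1–C9, closes ring A).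
4. Precursor: diazoketone ⇐ methyl ketone ⇐ ester; C5 quaternary centre and regiodefined enol silane ⇐ copper-catalysed Me3Al conjugate addition with silyl trapping; cyclohexenone ⇐ Birch reduction of an anisole; C4 ⇐ Rh/BINAP arylation of a crotonate.
5. Ring order: ring B (from the arene) first; ring A together with the cyclopropane in the key step; the cyclopropane is then opened.

Key step: step 7

Remark: atoms are numbered as in eremophilane (ring A = C1–C5 and C10; ring B = C5–C10; C15 = methyl on C4, C14 = methyl on C5, C11–C13 = isopropenyl on C7). β is the face of ring B that carries the C5 methyl. The target is then (4S,5R,7R,8R,9S,10S), a cis-decalin with H10 β. A crotonate ester replaces a pentenone as the C2–C4/C15 unit, because a side-chain ketone or its ketal cannot be carried past the enol silane (see steps 4–6).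

**Route**

Step 1
Reactants: 1 3-methoxyphenylboronic acid; 2 ethyl (E)-but-2-enoate
Product: 4 (S)-3-(3-methoxyphenyl)butanoic acid, via ethyl (S)-3-(3-methoxyphenyl)butanoate 3 (not isolated)
Conditions: Rh(acac)(C2H4)2 (3 mol %), (R)-BINAP (3.3 mol %), dioxane/H2O 10:1, 100 °C; then LiOH·H2O, 50 °C; aq. HCl
Reagents that add atoms: lithium hydroxide [Li+].[OH-]
Why: Rhodium-catalysed asymmetric 1,4-addition of an arylboronic acid to an E-enoate (Hayashi–Miyaura reaction) should set C4 as S, the ligand antipode being the one that gives the S acid ((R)-BINAP on the accepted facial model for E acceptors), and saponification in the same aqueous medium does not touch the β-stereocentre.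

Step 2
Reactants: 4 (S)-3-(3-methoxyphenyl)butanoic acid
Product: 6 (S)-3-(3-oxocyclohex-1-en-1-yl)butanoic acid, via (S)-3-(5-methoxycyclohexa-1,4-dien-1-yl)butanoic acid 5 (not isolated)
Conditions: Li, NH3(l)/THF, t-BuOH, −78 → −33 °C; NH4Cl; then 1 M HCl, THF, rt
Reagents that add atoms: water O
Why: Birch reduction of the anisole ring (the carboxylate is inert) should give the 2,5-dihydroanisole with both substituents on sp2 carbons, and mild acid hydrolysis of the enol ether with conjugation gives the 3-substituted cyclohex-2-enone without enolising toward the C4 stereocentre.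

Step 3
Reactants: 6 (S)-3-(3-oxocyclohex-1-en-1-yl)butanoic acid
Product: 7 methyl (S)-3-(3-oxocyclohex-1-en-1-yl)butanoate
Conditions: MeI, K2CO3, DMF, rt
Reagents that add atoms: iodomethane CI
Why: O-alkylation of the carboxylate (SN2 esterification) gives an ester that tolerates Me3Al at low temperature, whereas a free side-chain ketone would be attacked by the ring enolate formed in step 4.

Step 4
Reactants: 7 methyl (S)-3-(3-oxocyclohex-1-en-1-yl)butanoate
Product: 9 methyl (S)-3-[(R)-3-(tert-butyldimethylsilyloxy)-1-methylcyclohex-2-en-1-yl]butanoate, via dimethylaluminium enolate 8 (not isolated)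
Conditions: Me3Al (2 equiv), Cu(OTf)2 (5 mol %), L* (10 mol %), Et2O, −30 °C; then TBSOTf, THF, −30 → 0 °C
Reagents that add atoms: trimethylaluminium C[Al](C)C; tert-butyldimethylsilyl trifluoromethanesulfonate CC(C)(C)[Si](C)(C)OS(=O)(=O)C(F)(F)F
Why: Copper-catalysed asymmetric conjugate addition of Me3Al to a β,β-disubstituted cyclohexenone (L* = BINOL-derived phosphoramidite of bis(1-phenylethyl)amine, antipode chosen for methyl delivery to the Si face of C5) should set the C5 quaternary centre as R under ligand control, and O-silylation of the aluminium enolate fixes the C9=C10 enol silane, which cannot be made regioselectively from the ketone.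

Step 5
Reactants: 9 methyl (S)-3-[(R)-3-(tert-butyldimethylsilyloxy)-1-methylcyclohex-2-en-1-yl]butanoate
Product: 11 (S)-4-[(R)-3-(tert-butyldimethylsilyloxy)-1-methylcyclohex-2-en-1-yl]pentan-2-one, via N-methoxy-N-methylamide 10 (not isolated)
Conditions: MeNHOMe·HCl (1.6 equiv), MeMgCl (5 equiv), THF, −20 → 0 °C; aq. NH4Cl
Reagents that add atoms: N,O-dimethylhydroxylamine hydrochloride CNOC.Cl (amide nitrogen of 10); methylmagnesium chloride C[Mg]Cl
Why: One-pot aminolysis of the ester to the Weinreb amide and Grignard addition gives the methyl ketone through a stable magnesium chelate that prevents over-addition, under basic conditions that a TBS enol ether tolerates.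

Step 6
Reactants: 11 (S)-4-[(R)-3-(tert-butyldimethylsilyloxy)-1-methylcyclohex-2-en-1-yl]pentan-2-one
Product: 13 (S)-1-diazo-4-[(R)-3-(tert-butyldimethylsilyloxy)-1-methylcyclohex-2-en-1-yl]pentan-2-one, via trifluoroacetyl ketone 12 (not isolated)
Conditions: LiN(SiMe3)2, THF, −78 °C; CF3CO2CH2CF3; then MsN3, Et3N, H2O (1 equiv), MeCN, rt
Reagents that add atoms: 2,2,2-trifluoroethyl trifluoroacetate FC(F)(F)COC(=O)C(F)(F)F (trifluoroacetyl group of 12); methanesulfonyl azide CS(=O)(=O)N=[N+]=[N-]
Why: Kinetic deprotonation at the methyl group, Claisen trifluoroacetylation and detrifluoroacetylative diazo transfer (Regitz-type) install the diazo group at C1 under basic, non-acidic conditions that leave the enol silane intact.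

Step 7
Reactants: 13 (S)-1-diazo-4-[(R)-3-(tert-butyldimethylsilyloxy)-1-methylcyclohex-2-en-1-yl]pentan-2-one
Product: 14 9β-(tert-butyldimethylsilyloxy)-4β,5β-dimethyl-1,9-cyclo-10βH-decalin-2-one (C1–C9 bond on the α face of ring B; H1 and H10 and OSi on one face of the cyclopropane)
Conditions: Rh2(OAc)4 (1 mol %), CH2Cl2, rt, slow addition of 13
Reagents that add atoms: none
Why: Loss of N2 on Rh2(OAc)4 gives an electrophilic rhodium carbenoid at C1 that adds in a concerted, asynchronous [2+1] fashion to the electron-rich C9=C10 enol silane, forming C1–C10 and the temporary C1–C9 bond; the closest known reaction type is the intramolecular cyclopropanation of silyl enol ethers by α-diazoketones. Ring A (C1, C2, C3, C4, C5, C10) closes as a six-membered ring through the four-atom tether C2–C5, as a 1-diazohept-6-en-2-one gives a bicyclo[4.1.0]heptan-2-one, and the cyclopropane C1–C9–C10 closes in the same event by suprafacial addition across the alkene. All three new stereocentres are governed by the C5 quaternary centre: the tether reaches only the face of the enol silane on which C4 stands, so C1 is cis to C4 on ring B and H10 falls on the side of the C5 methyl (cis ring fusion), while syn addition places H1, H10 and the silyloxy group on one face of the three-membered ring. The step needs chemoselectivity for cyclopropanation over C–H insertion and carbene dimerisation; the only C–H bond in 1,5-relation to the carbenoid is a primary one of the C15 methyl, the enol silane is far more nucleophilic, and slow addition keeps the diazo concentration low. Facial selectivity needs no external control, since the opposite face is out of reach of the tether.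

Step 8
Reactants: 14 9β-(tert-butyldimethylsilyloxy)-4β,5β-dimethyl-1,9-cyclo-10βH-decalin-2-one
Product: 15 (4S,5R,10S)-4,5-dimethyl-cis-decalin-2,9-dione
Conditions: n-Bu4NF, AcOH, THF, 0 °C
Reagents that add atoms: none
Why: Fluoride-induced ring opening of the donor–acceptor (siloxy) cyclopropane (retro-aldol type) cleaves only C1–C9, the bond between the oxygen donor and the ketone acceptor, and the acetic acid buffer protonates the C2 enolate at C1 without epimerising C10.

Step 9
Reactants: 15 (4S,5R,10S)-4,5-dimethyl-cis-decalin-2,9-dione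
Product: 16 (4S,5R,10S)-2,2-(ethylenedioxy)-4,5-dimethyl-cis-decalin-9-one
Conditions: (Me3SiOCH2)2 (1.1 equiv), Me3SiOTf (5 mol %), CH2Cl2, −78 °C; pyridine
Reagents that add atoms: 1,2-bis(trimethylsilyloxy)ethane C[Si](C)(C)OCCO[Si](C)(C)C
Why: Silyl-transfer ketalisation under aprotic conditions at low temperature should take the C2 ketone, which is flanked by two methylene groups, in preference to the C9 ketone next to the ring-fusion methine, and it avoids the enolisation that could epimerise C10.

Step 10
Reactants: 16 (4S,5R,10S)-2,2-(ethylenedioxy)-4,5-dimethyl-cis-decalin-9-one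
Product: 18 (4S,5R,10S)-2,2-(ethylenedioxy)-4,5-dimethyl-cis-decal-7-en-9-one, via trimethylsilyl enol ether 17 (not isolated)
Conditions: LiN(i-Pr)2, THF, −78 °C; Me3SiCl; then Pd(OAc)2 (1.1 equiv), MeCN, rt
Reagents that add atoms: chlorotrimethylsilane C[Si](C)(C)Cl (silyl group of 17)
Why: Kinetic deprotonation occurs at the C8 methylene and not at the hindered C10 methine, and Saegusa–Ito oxidation of the resulting enol silane (palladium enolate, β-hydride elimination from C7) gives the Δ7-en-9-one.

Step 11
Reactants: 18 (4S,5R,10S)-2,2-(ethylenedioxy)-4,5-dimethyl-cis-decal-7-en-9-one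
Product: 19 2,2-(ethylenedioxy)-4β,5β-dimethyl-10βH-decal-7-en-9α-ol
Conditions: NaBH4, CeCl3·7H2O, MeOH, −78 °C
Reagents that add atoms: none
Why: Luche 1,2-reduction should deliver hydride to the β (convex) face of C9, because the α face is covered by ring A (the inward C4–H and C3), giving the 9α-alcohol and ending the risk of epimerisation at C10.

Step 12
Reactants: 19 2,2-(ethylenedioxy)-4β,5β-dimethyl-10βH-decal-7-en-9α-ol
Product: 20 7α,8α-epoxy-2,2-(ethylenedioxy)-4β,5β-dimethyl-10βH-decalin-9α-ol
Conditions: VO(acac)2 (5 mol %), t-BuOOH, CH2Cl2, 0 °C → rt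
Reagents that add atoms: tert-butyl hydroperoxide CC(C)(C)OO
Why: Vanadium-catalysed hydroxyl-directed epoxidation delivers oxygen from the vanadate ester of the allylic 9α-alcohol to the same face of C7=C8, which sets the C8 oxygen α.

Step 13
Reactants: 20 7α,8α-epoxy-2,2-(ethylenedioxy)-4β,5β-dimethyl-10βH-decalin-9α-ol
Product: 21 7α,8α-epoxy-2,2-(ethylenedioxy)-4β,5β-dimethyl-9α-(trimethylsilyloxy)-10βH-decalin
Conditions: Me3SiCl, imidazole, CH2Cl2, 0 °C
Reagents that add atoms: chlorotrimethylsilane C[Si](C)(C)Cl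
Why: Silyl ether formation masks O9 so that no metal alkoxide sits beside the epoxide in step 14, where it could steer the organocopper reagent to C8.

Step 14
Reactants: 21 7α,8α-epoxy-2,2-(ethylenedioxy)-4β,5β-dimethyl-9α-(trimethylsilyloxy)-10βH-decalin; 22 isopropenylmagnesium bromide
Product: 24 (4S,5R,7R,8R,9S,10S)-2,2-(ethylenedioxy)-10βH-eremophil-11-ene-8α,9α-diol, via 9-O-trimethylsilyl diol 23 (not isolated)
Conditions: 22 (4 equiv), CuI (20 mol %), THF, −30 → 0 °C; NH4Cl; then K2CO3, MeOH, rt
Reagents that add atoms: none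
Why: Copper-catalysed Grignard opening of the epoxide (SN2, inversion) should occur at C7, the carbon remote from the electron-withdrawing C9–O bond, by trans-diaxial attack on the β face through the half-chair that keeps the C9 silyloxy group pseudo-equatorial; this places isopropenyl β at C7 and leaves the C8 oxygen α, and methanolysis of the silyl ether then frees the diol.

Step 15
Reactants: 24 (4S,5R,7R,8R,9S,10S)-2,2-(ethylenedioxy)-10βH-eremophil-11-ene-8α,9α-diol; 25 tiglic acid
Product: 26 (4S,5R,7R,8R,9S,10S)-2,2-(ethylenedioxy)-10βH-eremophil-11-ene-8α,9α-diyl bis[(E)-2-methylbut-2-enoate]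
Conditions: 25 (6 equiv), 2,4,6-Cl3C6H2COCl, Et3N, PhMe, rt; then 24, DMAP, 80 °C
Reagents that add atoms: none
Why: Yamaguchi esterification through the mixed anhydride is the standard way to acylate hindered secondary alcohols with tiglic acid without E/Z isomerisation, and an excess with heating should also acylate the axial 9α-hydroxyl.

Step 16
Reactants: 26 (4S,5R,7R,8R,9S,10S)-2,2-(ethylenedioxy)-10βH-eremophil-11-ene-8α,9α-diyl bis[(E)-2-methylbut-2-enoate]
Product: 27 (4S,5R,7R,8R,9S,10S)-2-oxo-10βH-eremophil-11-ene-8α,9α-diyl bis[(E)-2-methylbut-2-enoate] (CNP0249036.2)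
Conditions: PPTS, acetone/H2O 10:1, 55 °C
Reagents that add atoms: water O
Why: Mild acid-catalysed hydrolysis of the dioxolane releases the C2 ketone without affecting the tiglate esters or the isopropenyl group, and no stereocentre is α to an enolisable position that matters.

**Compound list**

1 | 3-methoxyphenylboronic acid | COc1cccc(B(O)O)c1 | starting material
2 | ethyl (E)-but-2-enoate | C/C=C/C(=O)OCC | starting material
3 | ethyl (S)-3-(3-methoxyphenyl)butanoate | CCOC(=O)C[C@@H](c1cccc(OC)c1)C | intermediate (not isolated)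
4 | (S)-3-(3-methoxyphenyl)butanoic acid | OC(=O)C[C@@H](c1cccc(OC)c1)C | intermediate
5 | (S)-3-(5-methoxycyclohexa-1,4-dien-1-yl)butanoic acid | OC(=O)C[C@@H](C1=CCC=C(OC)C1)C | intermediate (not isolated)
6 | (S)-3-(3-oxocyclohex-1-en-1-yl)butanoic acid | OC(=O)C[C@@H](C1=CC(=O)CCC1)C | intermediate
7 | methyl (S)-3-(3-oxocyclohex-1-en-1-yl)butanoate | COC(=O)C[C@@H](C1=CC(=O)CCC1)C | intermediate
8 | dimethylaluminium enolate of methyl (S)-3-[(R)-1-methyl-3-oxocyclohexyl]butanoate | COC(=O)C[C@@H]([C@@]1(C)CCCC(O[Al](C)C)=C1)C | intermediate (not isolated)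
9 | methyl (S)-3-[(R)-3-(tert-butyldimethylsilyloxy)-1-methylcyclohex-2-en-1-yl]butanoate | COC(=O)C[C@@H]([C@@]1(C)CCCC(O[Si](C)(C)C(C)(C)C)=C1)C | intermediate
10 | (S)-N-methoxy-N-methyl-3-[(R)-3-(tert-butyldimethylsilyloxy)-1-methylcyclohex-2-en-1-yl]butanamide | CON(C)C(=O)C[C@@H]([C@@]1(C)CCCC(O[Si](C)(C)C(C)(C)C)=C1)C | intermediate (not isolated)
11 | (S)-4-[(R)-3-(tert-butyldimethylsilyloxy)-1-methylcyclohex-2-en-1-yl]pentan-2-one | CC(=O)C[C@@H]([C@@]1(C)CCCC(O[Si](C)(C)C(C)(C)C)=C1)C | intermediate
12 | (S)-1,1,1-trifluoro-6-[(R)-3-(tert-butyldimethylsilyloxy)-1-methylcyclohex-2-en-1-yl]heptane-2,4-dione | FC(F)(F)C(=O)CC(=O)C[C@@H]([C@@]1(C)CCCC(O[Si](C)(C)C(C)(C)C)=C1)C | intermediate (not isolated)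
13 | (S)-1-diazo-4-[(R)-3-(tert-butyldimethylsilyloxy)-1-methylcyclohex-2-en-1-yl]pentan-2-one | [N-]=[N+]=CC(=O)C[C@@H]([C@@]1(C)CCCC(O[Si](C)(C)C(C)(C)C)=C1)C | intermediate (key-step precursor)
14 | 9β-(tert-butyldimethylsilyloxy)-4β,5β-dimethyl-1,9-cyclo-10βH-decalin-2-one | C1C[C@@]2(C)[C@H]([C@@H]3C(=O)C[C@@H]2C)[C@@]3(O[Si](C)(C)C(C)(C)C)C1 | intermediate (key-step product)
15 | (4S,5R,10S)-4,5-dimethyl-cis-decalin-2,9-dione | C1CC[C@@]2(C)[C@H](CC(=O)C[C@@H]2C)C1=O | intermediate
16 | (4S,5R,10S)-2,2-(ethylenedioxy)-4,5-dimethyl-cis-decalin-9-one | C1CC[C@@]2(C)[C@H](CC3(OCCO3)C[C@@H]2C)C1=O | intermediate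
17 | 2,2-(ethylenedioxy)-4β,5β-dimethyl-9-(trimethylsilyloxy)-10βH-decal-8-ene | C1C[C@@]2(C)[C@H](CC3(OCCO3)C[C@@H]2C)C(O[Si](C)(C)C)=C1 | intermediate (not isolated)
18 | (4S,5R,10S)-2,2-(ethylenedioxy)-4,5-dimethyl-cis-decal-7-en-9-one | C1=CC[C@@]2(C)[C@H](CC3(OCCO3)C[C@@H]2C)C1=O | intermediate
19 | 2,2-(ethylenedioxy)-4β,5β-dimethyl-10βH-decal-7-en-9α-ol | C1=CC[C@@]2(C)[C@H](CC3(OCCO3)C[C@@H]2C)[C@@H]1O | intermediate
20 | 7α,8α-epoxy-2,2-(ethylenedioxy)-4β,5β-dimethyl-10βH-decalin-9α-ol | [C@@H]12C[C@@]3(C)[C@H](CC4(OCCO4)C[C@@H]3C)[C@H](O)[C@@H]1O2 | intermediate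
21 | 7α,8α-epoxy-2,2-(ethylenedioxy)-4β,5β-dimethyl-9α-(trimethylsilyloxy)-10βH-decalin | [C@@H]12C[C@@]3(C)[C@H](CC4(OCCO4)C[C@@H]3C)[C@H](O[Si](C)(C)C)[C@@H]1O2 | intermediate
22 | isopropenylmagnesium bromide | C=C(C)[Mg]Br | starting material
23 | 2,2-(ethylenedioxy)-9α-(trimethylsilyloxy)-10βH-eremophil-11-en-8α-ol | C=C(C)[C@H]1C[C@@]2(C)[C@H](CC3(OCCO3)C[C@@H]2C)[C@H](O[Si](C)(C)C)[C@@H]1O | intermediate (not isolated)
24 | (4S,5R,7R,8R,9S,10S)-2,2-(ethylenedioxy)-10βH-eremophil-11-ene-8α,9α-diol | C=C(C)[C@H]1C[C@@]2(C)[C@H](CC3(OCCO3)C[C@@H]2C)[C@H](O)[C@@H]1O | intermediate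
25 | tiglic acid, (E)-2-methylbut-2-enoic acid | C/C=C(\C)C(=O)O | starting material
26 | (4S,5R,7R,8R,9S,10S)-2,2-(ethylenedioxy)-10βH-eremophil-11-ene-8α,9α-diyl bis[(E)-2-methylbut-2-enoate] | C=C(C)[C@H]1C[C@@]2(C)[C@H](CC3(OCCO3)C[C@@H]2C)[C@H](OC(=O)/C(C)=C/C)[C@@H]1OC(=O)/C(C)=C/C | intermediate
27 | (4S,5R,7R,8R,9S,10S)-2-oxo-10βH-eremophil-11-ene-8α,9α-diyl bis[(E)-2-methylbut-2-enoate] (CNP0249036.2) | C=C(C)[C@H]1C[C@@]2(C)[C@H](CC(=O)C[C@@H]2C)[C@H](OC(=O)/C(C)=C/C)[C@@H]1OC(=O)/C(C)=C/C | target

**Step count**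

Total steps: 16. Longest linear sequence: 16 steps (1 and 2 to 27); the key-step precursor 13 is reached in 6 steps.

**Steps most likely to fail**

Step 14. The organocopper reagent may attack C8 instead of C7. The ring B half-chair that allows trans-diaxial attack at C8 is also accessible, and the one leading to C7 attack puts the nucleophile syn-axial to the C5 methyl. Lewis-acid rearrangement of the epoxide is a second possible loss. The fallback sets out from enone 18 and returns at 26.
- Copper-catalysed conjugate addition of 22 (CuBr·SMe2, Me3SiCl, THF, −78 °C) puts the isopropenyl group on C7 and traps the enolate as the 7β-isopropenyl trimethylsilyl enol ether F1.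
- Rubottom oxidation (dimethyldioxirane, −78 °C; citric acid, MeOH) should give the 8β-hydroxy-9-ketone F2 by axial attack on the open β face.
- Mitsunobu esterification with 25 (PPh3, DIAD) inverts C8 to the 8α-tigloyloxy-9-ketone F3.
- NaBH4/CeCl3 adds hydride from the β face to give the 9α-hydroxy-8α-tiglate F4, and Yamaguchi tigloylation of the remaining hydroxyl gives 26.
- In this variant C7 rests on β-face selectivity of the conjugate addition, which is not secured, instead of on the regiochemistry of an epoxide opening.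

Step 4. Conjugate addition may be slow at a β-carbon flanked by the branched side chain. Facial control by the ligand may be eroded by the neighbouring C4 stereocentre, and O-silylation of the aluminium enolate may be incomplete. The fallback sets out from 7 and returns at 9.
- Corey–Bakshi–Shibata reduction of the enone gives the (S)-allylic alcohol F5.
- Hydroxyl-directed Simmons–Smith cyclopropanation (Et2Zn, CH2I2) adds the methylene group syn to the hydroxyl to give the cyclopropyl carbinol F6.
- Dess–Martin oxidation gives the cyclopropyl ketone F7.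
- Li in NH3/THF at −78 °C (2.2 equiv, no proton donor) cleaves the exocyclic cyclopropane bond that overlaps with the carbonyl π system. This reveals the C5 methyl and, regiospecifically, the C9=C10 lithium enolate, which is silylated with TBSCl to give 9.
- The quaternary centre then comes from a reagent-controlled carbinol and a directed cyclopropanation, not from a catalytic conjugate addition.

Step 7. The carbenoid may be diverted into C–H insertion (C15 methyl or C6 methylene) or into carbene dimerisation, or the strained siloxycyclopropane may open on the catalyst. The fallback sets out from 11 and returns at 15.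
- Kinetic silylation of the methyl ketone (LiN(SiMe3)2, Me3SiCl, −78 °C) gives the bis(silyl enol ether) F8.
- Oxidative intramolecular coupling of the two enol silanes with (NH4)2Ce(NO3)6 and NaHCO3 in MeCN at −10 °C forms C1–C10 directly and should give dione 15.
- The tether again fixes H10 cis to the C5 methyl.

**Further compounds**

F1 | step 14 | 2,2-(ethylenedioxy)-9-(trimethylsilyloxy)-10βH-eremophila-8,11-diene (7β-isopropenyl) | C=C(C)[C@H]1C[C@@]2(C)[C@H](CC3(OCCO3)C[C@@H]2C)C(O[Si](C)(C)C)=C1
F2 | step 14 | 2,2-(ethylenedioxy)-8β-hydroxy-10βH-eremophil-11-en-9-one | C=C(C)[C@H]1C[C@@]2(C)[C@H](CC3(OCCO3)C[C@@H]2C)C(=O)[C@H]1O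
F3 | step 14 | 2,2-(ethylenedioxy)-9-oxo-10βH-eremophil-11-en-8α-yl (E)-2-methylbut-2-enoate | C=C(C)[C@H]1C[C@@]2(C)[C@H](CC3(OCCO3)C[C@@H]2C)C(=O)[C@@H]1OC(=O)/C(C)=C/C
F4 | step 14 | 2,2-(ethylenedioxy)-9α-hydroxy-10βH-eremophil-11-en-8α-yl (E)-2-methylbut-2-enoate | C=C(C)[C@H]1C[C@@]2(C)[C@H](CC3(OCCO3)C[C@@H]2C)[C@H](O)[C@@H]1OC(=O)/C(C)=C/C
F5 | step 4 | methyl (S)-3-[(S)-3-hydroxycyclohex-1-en-1-yl]butanoate | COC(=O)C[C@@H](C1=C[C@@H](O)CCC1)C
F6 | step 4 | methyl (S)-3-(5-hydroxybicyclo[4.1.0]heptan-1-yl)butanoate, hydroxyl syn to the cyclopropane | COC(=O)C[C@@H]([C@]12C[C@H]1[C@@H](O)CCC2)C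
F7 | step 4 | methyl (S)-3-(5-oxobicyclo[4.1.0]heptan-1-yl)butanoate | COC(=O)C[C@@H]([C@]12C[C@H]1C(=O)CCC2)C
F8 | step 7 | (S)-4-[(R)-3-(tert-butyldimethylsilyloxy)-1-methylcyclohex-2-en-1-yl]-2-(trimethylsilyloxy)pent-1-ene | C=C(O[Si](C)(C)C)C[C@@H]([C@@]1(C)CCCC(O[Si](C)(C)C(C)(C)C)=C1)C
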